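## Structural features

The target is the 4-methoxybenzoate of a humulane-type alcohol: one eleven-membered carbocycle (C1–C11) with methyl groups at C3 and C7 and a gem-dimethyl group at C11, and no other ring except the oxirane fused at C6–C7. C1 (S) carries the ester oxygen and sits between the quaternary C11 and the E-trisubstituted C2=C3 olefin, so it is both neopentylic and allylic. The trans-trisubstituted oxirane (6R,7R, methyl on C7) lies across the ring in a 1,6-relation to C1, too far for a dependable relay, so the two stereo-elements must be set independently. The oxirane is acid-labile (transannular attack by C2=C3 is possible) and the allylic ester can ionise to a C1–C3 allyl cation, so late steps must stay neutral or basic. The real difficulty is closing a medium ring that contains an E-olefin while forming the hindered C1–C11 bond between a stereogenic carbinol and a quaternary carbon. The feature exploited is that C1–C11 with their four methyls are the farnesane chain joined head (C1, the oxygen-bearing carbon) to tail (C11, the isopropylidene carbon). C2=C3 and C6=C7 are the two E-olefins of (2E,6E)-farnesol, and the C1 oxygen is farnesol's own. The key step therefore closes C1–C11 by making the C9–C10–C11 allyl unit a nucleophile toward C1 as an aldehyde, the polarity-reversed copy of the 1,11-closure that forms the humulane ring in nature.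

## Logic of the disconnections

16 to 15: the two C–O bonds of the oxirane (C6–O, C7–O) are cut. The oxirane is the most fragile group and is best made last, and the E geometry of C6=C7 in 15 already encodes its trans arrangement. This removes two stereocentres and leaves a diene with a single stereocentre. The forward step must choose C6=C7 over C2=C3 and one olefin face regardless of C1, which calls for a chiral dioxirane and for the ester as an electronic shield of C2=C3.

15 to 13 and 14: the acyl–O bond is cut. The aryl ester is needed anyway and doubles as the deactivating group for C2=C3 in the epoxidation. The forward step must acylate a hindered carbinol without touching the C1–O bond, so that the configuration is retained.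

13 to 12: a C9=C10 double bond is added in the retrosynthetic direction. This turns C11 into an allylic terminus and exposes the homoallylic alcohol retron C1(OH)–C11–C10=C9. The forward step must saturate the disubstituted olefin in the presence of two trisubstituted ones.

12 to 9 (through 10 and 11): the ring bond C1–C11 is cut. It is the only ring bond that joins the carbinol carbon to the quaternary carbon, and cutting it opens the ring to an achiral open chain in which all fifteen carbons, both E-trisubstituted olefins and the C1 oxygen are already in place. The forward step must bond the allyl unit through its dimethyl-substituted terminus C11, close the ring in preference to oligomers, and control the face of the formyl group with a ligand on the metal.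

9 to 8: the C9–Br bond is cut with allylic transposition to a C11–OH group. The tertiary allylic alcohol is what a terminal epoxide delivers. The forward bromination must tolerate the enal; the regio- and stereochemistry of the bromide are irrelevant because all isomers converge on one allylmetal.

8 to 7: the C1 oxidation level is adjusted. The forward step must oxidise the primary allylic alcohol only.

7 to 4 (through 5 and 6): the C9=C10 bond and the C11–OH group are traced back to the 10,11-epoxide by cutting C10–O. The forward sequence needs nucleophilic opening at C10 and elimination toward C9 only.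

4 to 3 to 2 to 1: the C10–O and C10–Br bonds are cut back to the terminal olefin. The forward steps must single out the terminal trisubstituted olefin among three, which the acetate and the aqueous medium secure.

## Other disconnections considered

Alternative 1: Cut C1–C2, the bond between the carbinol and the olefin, which is the first disconnection that comes to mind. The forward key step would be a NiCl2/CrCl2-mediated alkenyl iodide–aldehyde macrocyclisation of (6R,7R,10E)-6,7-epoxy-11-iodo-2,2,6,10-tetramethylundec-10-enal A1, followed by acylation. A1 has to be assembled from separate pieces (neopentyl aldehyde terminus, epoxide by asymmetric epoxidation, E-iodoalkene by carbometalation), which is well over a dozen steps. The ring would close at the most hindered aldehyde possible, the quaternary carbon is made separately, and C1 is left to remote induction from the oxirane. The chosen plan makes the ring, the quaternary carbon and C1 in one step from a chain taken whole from a C15 terpene.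

Alternative 2: Cut C1–C11 between two fragments and close the ring at C9=C10. The forward steps would be reagent-controlled tert-prenylation of (2E,6E)-3,7-dimethyldeca-2,6,9-trienal A3 with γ,γ-dimethylallyl-diisopinocampheylborane to give (4E,8E,10S)-4,8,11,11-tetramethyltrideca-1,4,8,12-tetraen-10-ol A2, then ring-closing metathesis with a second-generation Grubbs catalyst to 12. This sets C1 reliably, but the metathesis must engage a vinyl group on a quaternary carbon next to a skipped diene that is prone to isomerisation. A3 also needs its own multistep synthesis from a geraniol derivative. The plan reaches the same compound 12 in more steps, and its ring closure settles no stereochemistry.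

Alternative 3: Regard the target as a seco-caryophyllane and reconnect C2–C10, which leads to commercial (−)-caryophyllene oxide A4. Its (4R,5R)-oxirane is the target's C6/C7 oxirane and all fifteen carbons map. The forward key step would be hydrogen-atom transfer (Fe(acac)3, PhSiH3) to the exocyclic methylene and β-scission of the resulting cyclobutylcarbinyl radical. This would expand the nine-membered ring to (1E,5R,6R)-5,6-epoxy-2,6,10,10-tetramethylcycloundec-1-ene A5. The fragmentation leaves C1 as an unfunctionalised methylene beside the quaternary carbon. A later allylic oxidation would have to prefer C1 over C4 and the C3 methyl and set its configuration, against the usual selectivity of such oxidations. The scission could also break the C1–C2 cyclobutane bond, and the geometry of the new olefin is not under control. The hardest stereocentre would thus be untouched by the key step.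

Key step: step 7

Assumption: one antipode of the oxazoline–sulfonamide ligand is taken to deliver C11 to the Re face of the formyl group; the two are equally accessible, and the sense of induction is not assigned in advance.

## Route

Step 1
Reactants: 1 (2E,6E)-farnesol
Product: 2 (2E,6E)-farnesyl acetate
Conditions: Ac2O, pyridine, 4-(dimethylamino)pyridine (cat.), CH2Cl2, 0 °C to rt
Reagents that add atoms: acetic anhydride, CC(=O)OC(C)=O
Why: Standard O-acylation; the acetate inductively deactivates C2=C3 toward the electrophilic bromine of step 2, and no stereocentre is formed.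

Step 2
Reactants: 2 (2E,6E)-farnesyl acetate
Product: 3 (2E,6E)-10-bromo-11-hydroxy-3,7,11-trimethyldodeca-2,6-dien-1-yl acetate (racemic)
Conditions: NBS, THF/H2O, 0 °C
Reagents that add atoms: N-bromosuccinimide, O=C1CCC(=O)N1Br; water, O
Why: Bromohydrin formation; in the aqueous medium the chain coils and the terminal C10=C11 olefin, remote from the acetate, should react first, with water opening the bromonium ion at the more substituted C11. The racemic C10 centre is erased in step 4.

Step 3
Reactants: 3 (2E,6E)-10-bromo-11-hydroxy-3,7,11-trimethyldodeca-2,6-dien-1-yl acetate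
Product: 4 (2E,6E)-10,11-epoxy-3,7,11-trimethyldodeca-2,6-dien-1-ol (racemic)
Conditions: K2CO3, MeOH, rt
Reagents that add atoms: none
Why: Intramolecular Williamson closure of the bromohydrin (SN2 at C10) with concurrent methanolysis of the acetate; the two E-olefins are untouched.

Step 4
Reactants: 4 (2E,6E)-10,11-epoxy-3,7,11-trimethyldodeca-2,6-dien-1-ol
Product: 7 (2E,6E,9E)-3,7,11-trimethyldodeca-2,6,9-triene-1,11-diol, via hydroxy selenide 5 (not isolated), via selenoxide 6 (not isolated)
Conditions: PhSeSePh, NaBH4, EtOH, rt to 78 °C; then 30% H2O2, pyridine, THF, 0 °C to rt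
Reagents that add atoms: none
Why: Epoxide to allylic alcohol through a β-hydroxy selenide: sodium benzeneselenolate opens the epoxide by SN2 at the secondary C10, and oxidation gives selenoxide 6. Its syn-elimination can only run toward C9 (C11 has no hydrogen) and should give the E-disubstituted olefin, which removes the C10 stereocentre.

Step 5
Reactants: 7 (2E,6E,9E)-3,7,11-trimethyldodeca-2,6,9-triene-1,11-diol
Product: 8 (2E,6E,9E)-11-hydroxy-3,7,11-trimethyldodeca-2,6,9-trienal
Conditions: MnO2, CH2Cl2, rt
Reagents that add atoms: none
Why: MnO2 oxidises only the primary allylic alcohol (the tertiary one has no carbinol hydrogen) under neutral conditions that should preserve the 2E geometry.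

Step 6
Reactants: 8 (2E,6E,9E)-11-hydroxy-3,7,11-trimethyldodeca-2,6,9-trienal
Product: 9 (2E,6E)-9-bromo-3,7,11-trimethyldodeca-2,6,10-trienal (racemic at C9)
Conditions: PBr3, pyridine (cat.), Et2O, −30 to 0 °C; used crude
Reagents that add atoms: phosphorus tribromide, BrP(Br)Br
Why: Bromination of a tertiary allylic alcohol with allylic transposition (SN2'-type collapse of the phosphite), which should give the more stable secondary bromide with the trisubstituted C10=C11 olefin. The configuration at C9 and the position of bromine within the allyl unit are irrelevant, because step 7 passes through one common allylmetal.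

Step 7
Reactants: 9 (2E,6E)-9-bromo-3,7,11-trimethyldodeca-2,6,10-trienal
Product: 12 (1S,2E,6E,9E)-3,7,11,11-tetramethylcycloundeca-2,6,9-trien-1-ol, via allylchromium species 10 (not isolated), via chromium alkoxide 11 (not isolated)
Conditions: CrCl2 (6 equiv), N-[2-(4-isopropyl-4,5-dihydro-1,3-oxazol-2-yl)-6-methylphenyl]methanesulfonamide (6.6 equiv; ligand enantiomer chosen for 1S), Et3N (6.6 equiv), THF, rt, complex preformed; 9 added by syringe pump (final 2 mM); aqueous work-up
Reagents that add atoms: none
Why: Intramolecular Nozaki–Hiyama carbonyl allylation: two one-electron transfers from divalent chromium convert the C–Br bond of 9 into the σ-allyl species 10 of trivalent chromium, with the metal on the less substituted terminus C9 whatever isomer of the bromide is used, so all isomers converge. Species 10 should add to its own formyl group through the six-membered, metal-bridged SE2' transition state typical of allylchromium reagents, so the C–C bond forms at the γ-terminus C11, just as prenylchromium reagents give α,α-dimethyl homoallylic alcohols; this closes the eleven-membered ring in an 11-exo-trig sense at C=O with the transposed C9=C10 bond inside the ring, and creates the quaternary C11 and the carbinol C1 in one event. The competing α-attack would need chromium on the tertiary carbon and would give a nine-membered ring holding two E-trisubstituted olefins, so electronic and strain factors both favour C11, and the product has the strain-tolerant triene pattern of the humulene ring. C1 is the only new stereocentre (C11 carries two identical methyls) and is set by the chiral oxazoline–sulfonamide on chromium, which should direct C11 to the Re face of the coordinated aldehyde (O > C2 > H) and so give 1S; the substrate has no stereocentre that could oppose the ligand. The new C9=C10 olefin is expected to be E for reasons of ring strain, but its geometry is immaterial because step 8 removes it. The step needs 1,2-addition to the enal, which is normal for allylchromium reagents, and ring closure over oligomerisation, which slow addition at high dilution should secure; any residual enantiomer would become a separable diastereomer in step 10. Aqueous work-up hydrolyses alkoxide 11 to 12.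

Step 8
Reactants: 12 (1S,2E,6E,9E)-3,7,11,11-tetramethylcycloundeca-2,6,9-trien-1-ol
Product: 13 (1S,2E,6E)-3,7,11,11-tetramethylcycloundeca-2,6-dien-1-ol
Conditions: 2-nitrobenzenesulfonyl hydrazide, Et3N, CH2Cl2, rt
Reagents that add atoms: none
Why: Diimide reduction: the concerted syn transfer of H2 discriminates by substitution, so the E-disubstituted C9=C10 olefin should be reduced well before the two trisubstituted olefins. No stereocentre is formed or touched.

Step 9
Reactants: 13 (1S,2E,6E)-3,7,11,11-tetramethylcycloundeca-2,6-dien-1-ol; 14 4-methoxybenzoyl chloride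
Product: 15 (1S,2E,6E)-3,7,11,11-tetramethylcycloundeca-2,6-dien-1-yl 4-methoxybenzoate
Conditions: Et3N, 4-(dimethylamino)pyridine, CH2Cl2, 40 °C
Reagents that add atoms: 4-methoxybenzoyl chloride (14), COc1ccc(C(Cl)=O)cc1
Why: Acylation with nucleophilic catalysis (acylpyridinium) should overcome the hindrance of the neopentyl-type carbinol; the bond formed is O–acyl, so C1 keeps its configuration.

Step 10
Reactants: 15 (1S,2E,6E)-3,7,11,11-tetramethylcycloundeca-2,6-dien-1-yl 4-methoxybenzoate
Product: 16 (1S,2E,6R,7R)-6,7-epoxy-3,7,11,11-tetramethylcycloundec-2-en-1-yl 4-methoxybenzoate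
Conditions: Shi ketone (D-fructose-derived, 1,2:4,5-di-O-isopropylidene-β-D-erythro-2,3-hexodiulo-2,6-pyranose, 0.3 equiv), KHSO5 (as 2KHSO5·KHSO4·K2SO4), K2CO3, Bu4NHSO4 (cat.), MeCN/CH2(OMe)2/aq. Na2B4O7, 0 °C
Reagents that add atoms: potassium peroxymonosulfate, [K+].[O-]S(=O)(=O)OO
Why: Shi asymmetric epoxidation: the dioxirane of the D-fructose-derived ketone transfers oxygen through a spiro transition state and gives R,R-epoxides from E-trisubstituted olefins, so the E geometry fixes the trans oxirane and the reagent should fix 6R,7R. C2=C3 is shielded by the electron-withdrawing allylic ester and the adjacent quaternary C11, and the buffered basic medium should preserve ester and oxirane.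

## Compound list

1 | (2E,6E)-farnesol | CC(C)=CCC/C(C)=C/CC/C(C)=C/CO | starting material
2 | (2E,6E)-farnesyl acetate | CC(C)=CCC/C(C)=C/CC/C(C)=C/COC(C)=O | intermediate
3 | (2E,6E)-10-bromo-11-hydroxy-3,7,11-trimethyldodeca-2,6-dien-1-yl acetate (racemic) | CC(C)(O)C(Br)CC/C(C)=C/CC/C(C)=C/COC(C)=O | intermediate
4 | (2E,6E)-10,11-epoxy-3,7,11-trimethyldodeca-2,6-dien-1-ol (racemic) | CC1(C)OC1CC/C(C)=C/CC/C(C)=C/CO | intermediate
5 | (2E,6E)-3,7,11-trimethyl-10-(phenylselanyl)dodeca-2,6-diene-1,11-diol | CC(C)(O)C([Se]c1ccccc1)CC/C(C)=C/CC/C(C)=C/CO | intermediate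
6 | (2E,6E)-3,7,11-trimethyl-10-(phenylseleninyl)dodeca-2,6-diene-1,11-diol | CC(C)(O)C([Se](=O)c1ccccc1)CC/C(C)=C/CC/C(C)=C/CO | intermediate
7 | (2E,6E,9E)-3,7,11-trimethyldodeca-2,6,9-triene-1,11-diol | CC(C)(O)/C=C/C/C(C)=C/CC/C(C)=C/CO | intermediate
8 | (2E,6E,9E)-11-hydroxy-3,7,11-trimethyldodeca-2,6,9-trienal | CC(C)(O)/C=C/C/C(C)=C/CC/C(C)=C/C=O | intermediate
9 | (2E,6E)-9-bromo-3,7,11-trimethyldodeca-2,6,10-trienal (racemic at C9) | CC(C)=CC(Br)C/C(C)=C/CC/C(C)=C/C=O | intermediate
10 | (2E,6E)-9-(dichlorochromio)-3,7,11-trimethyldodeca-2,6,10-trienal (ancillary ligand on chromium omitted) | CC(C)=CC([Cr](Cl)Cl)C/C(C)=C/CC/C(C)=C/C=O | intermediate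
11 | dichlorochromium (1S,2E,6E,9E)-3,7,11,11-tetramethylcycloundeca-2,6,9-trien-1-olate (ancillary ligand omitted) | Cl[Cr](Cl)O[C@H]1/C=C(\C)CC/C=C(\C)C/C=C/C1(C)C | intermediate
12 | (1S,2E,6E,9E)-3,7,11,11-tetramethylcycloundeca-2,6,9-trien-1-ol | O[C@H]1/C=C(\C)CC/C=C(\C)C/C=C/C1(C)C | intermediate
13 | (1S,2E,6E)-3,7,11,11-tetramethylcycloundeca-2,6-dien-1-ol | O[C@H]1/C=C(\C)CC/C=C(\C)CCCC1(C)C | intermediate
14 | 4-methoxybenzoyl chloride | COc1ccc(C(Cl)=O)cc1 | starting material
15 | (1S,2E,6E)-3,7,11,11-tetramethylcycloundeca-2,6-dien-1-yl 4-methoxybenzoate | COc1ccc(C(=O)O[C@H]2/C=C(\C)CC/C=C(\C)CCCC2(C)C)cc1 | intermediate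
16 | (1S,2E,6R,7R)-6,7-epoxy-3,7,11,11-tetramethylcycloundec-2-en-1-yl 4-methoxybenzoate | COc1ccc(C(=O)O[C@H]2/C=C(\C)CC[C@H]3O[C@]3(C)CCCC2(C)C)cc1 | target

## Step count and least certain steps

Total step count: 10. Longest linear sequence: 10 steps (1 to 16); 14 enters at step 9.

Step 7 (key step). The most likely failure is erosion of facial selectivity at the formyl group, because the strained bicyclic transition state of the ring closure, and not the ligand, may dictate the approach. Intermolecular coupling at insufficient dilution is the second concern. Fallback, setting out from 9 and returning at 12: cyclisation of 9 with CrCl2 alone in THF at high dilution should give racemic (2E,6E,9E)-3,7,11,11-tetramethylcycloundeca-2,6,9-trien-1-ol F1. Dess–Martin oxidation would give (2E,6E,9E)-3,7,11,11-tetramethylcycloundeca-2,6,9-trien-1-one F2, which cannot enolise toward C11. Corey–Bakshi–Shibata reduction with catecholborane and (R)-2-methyl-CBS-oxazaborolidine, in which the tertiary-alkyl side should act as the large group, is expected to return 12.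

Step 10. Oxygen transfer may occur to the wrong olefin face, because each ring conformer exposes only its peripheral face and the C1 substituent may bias the conformer population against the reagent. Partial epoxidation of C2=C3 is also possible. Fallback, setting out from 7 and returning at 16, with the epoxide made on the open chain where reagent control is most dependable:
- Selective acetylation of the primary hydroxyl gives (2E,6E,9E)-11-hydroxy-3,7,11-trimethyldodeca-2,6,9-trien-1-yl acetate F3.
- Shi epoxidation gives (2E,6R,7R,9E)-6,7-epoxy-11-hydroxy-3,7,11-trimethyldodeca-2,9-dien-1-yl acetate F4.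
- K2CO3 in MeOH gives (2E,6R,7R,9E)-6,7-epoxy-3,7,11-trimethyldodeca-2,9-diene-1,11-diol F5.
- MnO2 gives (2E,6R,7R,9E)-6,7-epoxy-11-hydroxy-3,7,11-trimethyldodeca-2,9-dienal F6.
- One-pot sulfonylation and bromide displacement (MsCl, Et3N, then LiBr), non-acidic to spare the oxirane, gives (2E,6R,7R)-9-bromo-6,7-epoxy-3,7,11-trimethyldodeca-2,10-dienal F7.
- Cyclisation as in step 7 gives (1S,2E,6R,7R,9E)-6,7-epoxy-3,7,11,11-tetramethylcycloundeca-2,9-dien-1-ol F8, in which a C1 epimer would be a separable diastereomer.
- Diimide gives (1S,2E,6R,7R)-6,7-epoxy-3,7,11,11-tetramethylcycloundec-2-en-1-ol F9, and acylation with 14 gives 16.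

Step 6. HBr formed in the flask may isomerise the enal olefin, add to C6=C7, or promote 1,4-elimination of the product toward a conjugated triene; the formyl group may also react with PBr3. Fallback, setting out from 7 and returning at 9, with the bromide made before the aldehyde:
- Silylation of the primary hydroxyl (TBSCl, imidazole) gives (2E,6E,9E)-1-(tert-butyldimethylsilyloxy)-3,7,11-trimethyldodeca-2,6,9-trien-11-ol F10.
- PBr3 with pyridine gives tert-butyl{[(2E,6E)-9-bromo-3,7,11-trimethyldodeca-2,6,10-trien-1-yl]oxy}dimethylsilane F11.
- HF·pyridine gives (2E,6E)-9-bromo-3,7,11-trimethyldodeca-2,6,10-trien-1-ol F12, and MnO2 gives 9.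

Step 8. Over-reduction of the trisubstituted olefins may set in if C9=C10, shielded on one side by the quaternary carbon, reacts more slowly than expected. Fallback, setting out from 12 and returning at 16, with the competing electron-rich olefin removed before the reduction:
- Acylation of 12 with 14 gives (1S,2E,6E,9E)-3,7,11,11-tetramethylcycloundeca-2,6,9-trien-1-yl 4-methoxybenzoate F13.
- Shi epoxidation, which prefers the trisubstituted C6=C7 to the hindered trans-disubstituted C9=C10, gives (1S,2E,6R,7R,9E)-6,7-epoxy-3,7,11,11-tetramethylcycloundeca-2,9-dien-1-yl 4-methoxybenzoate F14.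
- Diimide, which now competes only with the hindered, deactivated C2=C3, gives 16.

## Further compounds

F1 | step 7 | rac-(2E,6E,9E)-3,7,11,11-tetramethylcycloundeca-2,6,9-trien-1-ol | OC1/C=C(\C)CC/C=C(\C)C/C=C/C1(C)C
F2 | step 7 | (2E,6E,9E)-3,7,11,11-tetramethylcycloundeca-2,6,9-trien-1-one | O=C1/C=C(\C)CC/C=C(\C)C/C=C/C1(C)C
F3 | step 10 | (2E,6E,9E)-11-hydroxy-3,7,11-trimethyldodeca-2,6,9-trien-1-yl acetate | CC(=O)OC/C=C(\C)CC/C=C(\C)C/C=C/C(C)(C)O
F4 | step 10 | (2E,6R,7R,9E)-6,7-epoxy-11-hydroxy-3,7,11-trimethyldodeca-2,9-dien-1-yl acetate | CC(=O)OC/C=C(\C)CC[C@H]1O[C@]1(C)C/C=C/C(C)(C)O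
F5 | step 10 | (2E,6R,7R,9E)-6,7-epoxy-3,7,11-trimethyldodeca-2,9-diene-1,11-diol | OC/C=C(\C)CC[C@H]1O[C@]1(C)C/C=C/C(C)(C)O
F6 | step 10 | (2E,6R,7R,9E)-6,7-epoxy-11-hydroxy-3,7,11-trimethyldodeca-2,9-dienal | O=C/C=C(\C)CC[C@H]1O[C@]1(C)C/C=C/C(C)(C)O
F7 | step 10 | (2E,6R,7R)-9-bromo-6,7-epoxy-3,7,11-trimethyldodeca-2,10-dienal (mixture at C9) | O=C/C=C(\C)CC[C@H]1O[C@]1(C)CC(Br)C=C(C)C
F8 | step 10 | (1S,2E,6R,7R,9E)-6,7-epoxy-3,7,11,11-tetramethylcycloundeca-2,9-dien-1-ol | O[C@H]1/C=C(\C)CC[C@H]2O[C@]2(C)C/C=C/C1(C)C
F9 | step 10 | (1S,2E,6R,7R)-6,7-epoxy-3,7,11,11-tetramethylcycloundec-2-en-1-ol | O[C@H]1/C=C(\C)CC[C@H]2O[C@]2(C)CCCC1(C)C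
F10 | step 6 | (2E,6E,9E)-1-(tert-butyldimethylsilyloxy)-3,7,11-trimethyldodeca-2,6,9-trien-11-ol | CC(C)(O)/C=C/C/C(C)=C/CC/C(C)=C/CO[Si](C)(C)C(C)(C)C
F11 | step 6 | tert-butyl{[(2E,6E)-9-bromo-3,7,11-trimethyldodeca-2,6,10-trien-1-yl]oxy}dimethylsilane | CC(C)=CC(Br)C/C(C)=C/CC/C(C)=C/CO[Si](C)(C)C(C)(C)C
F12 | step 6 | (2E,6E)-9-bromo-3,7,11-trimethyldodeca-2,6,10-trien-1-ol | CC(C)=CC(Br)C/C(C)=C/CC/C(C)=C/CO
F13 | step 8 | (1S,2E,6E,9E)-3,7,11,11-tetramethylcycloundeca-2,6,9-trien-1-yl 4-methoxybenzoate | COc1ccc(C(=O)O[C@H]2/C=C(\C)CC/C=C(\C)C/C=C/C2(C)C)cc1
F14 | step 8 | (1S,2E,6R,7R,9E)-6,7-epoxy-3,7,11,11-tetramethylcycloundeca-2,9-dien-1-yl 4-methoxybenzoate | COc1ccc(C(=O)O[C@H]2/C=C(\C)CC[C@H]3O[C@]3(C)C/C=C/C2(C)C)cc1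
A1 | alternative 1 | (6R,7R,10E)-6,7-epoxy-11-iodo-2,2,6,10-tetramethylundec-10-enal | I/C=C(\C)CC[C@H]1O[C@]1(C)CCCC(C)(C)C=O
A2 | alternative 2 | (4E,8E,10S)-4,8,11,11-tetramethyltrideca-1,4,8,12-tetraen-10-ol | O[C@H](C(C)(C)C=C)/C=C(\C)CC/C=C(\C)CC=C
A3 | alternative 2 | (2E,6E)-3,7-dimethyldeca-2,6,9-trienal | O=C/C=C(\C)CC/C=C(\C)CC=C
A4 | alternative 3 | (−)-caryophyllene oxide, (1R,4R,5R,9S) | C[C@@]12CC[C@@H]3[C@H](CC3(C)C)C(=C)CC[C@H]1O2
A5 | alternative 3 | (1E,5R,6R)-5,6-epoxy-2,6,10,10-tetramethylcycloundec-1-ene | CC1(C)C/C=C(\C)CC[C@H]2O[C@]2(C)CCC1
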